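**Assumption (one line):** the sense of induction in the key step is assigned by the standard Rh/diene enone-face model, not by a recalled result on this exact substrate; it would be confirmed on the first batch by chiral HPLC/CD, and the (R,R)-ligand used instead if it is reversed.

## Retrosynthetic overview

1. Glabrol (2S) ⇐ its bis-MOM ether (mild acid unmasking as the last step).
2. Key disconnection is C2–C1' (not the usual chalcone / oxa-Michael): Rh/chiral-diene asymmetric 1,4-addition of a prenylated arylboronic acid to a prenylated chromone, which sets C2 directly.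
3. Chromone half ⇐ commercial 7-hydroxychromone via reverse-prenyl ether and aromatic Claisen rearrangement to C8.
4. Boronic acid half ⇐ 4-bromophenol via ortho C-prenylation, MOM protection and Li/B exchange.
5. Ring order: the pyranone ring is bought intact and both benzene rings are commercial; no ring is formed in the route, and the only stereocentre is set in the convergent step.

## Forward route

**Step 1**
Reactants: 1 (7-hydroxy-4H-chromen-4-one); 2 (3-chloro-3-methylbut-1-yne)
Product: 3, 7-[(2-methylbut-3-yn-2-yl)oxy]-4H-chromen-4-one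
Conditions: K2CO3, KI, CuI (cat.), acetone, reflux
Reagents that add atoms: 3-chloro-3-methylbut-1-yne, C#CC(C)(C)Cl
Why: Cu-assisted SN1-type O-propargylation of the only phenol (tertiary propargyl ether synthesis, routine for 7-hydroxycoumarins and chromones); 56 °C is too low for propargyl Claisen/chromene formation.

**Step 2**
Reactants: 3
Product: 4, 7-[(2-methylbut-3-en-2-yl)oxy]-4H-chromen-4-one
Conditions: H2 (1 atm), Lindlar catalyst, quinoline, EtOAc, rt
Reagents that add atoms: none
Why: Lindlar semihydrogenation stops at the terminal alkene and leaves the chromone C2=C3 vinylogous ester untouched.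

**Step 3**
Reactants: 4
Product: 5, 7-hydroxy-8-(3-methylbut-2-en-1-yl)-4H-chromen-4-one
Conditions: PhNEt2, 130 °C, Ar
Reagents that add atoms: none
Why: aromatic Claisen [3,3] rearrangement; allyl inversion turns the 1,1-dimethylallyl ether into a normal prenyl group, and C7–C8 bond fixation in the benzo-γ-pyrone directs migration to C8 over C6 (as for 7-allyloxy coumarins and flavones).

**Step 4**
Reactants: 5; 6 (chloromethyl methyl ether, MOMCl)
Product: 7, 7-(methoxymethoxy)-8-(3-methylbut-2-en-1-yl)-4H-chromen-4-one
Conditions: MOMCl, i-Pr2NEt, CH2Cl2, 0 °C to rt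
Reagents that add atoms: MOMCl, COCCl
Why: standard MOM etherification of an acidic phenol; MOM survives the aqueous base and aryl-rhodium of Step 8 and comes off under mild acid.

**Step 5**
Reactants: 8 (4-bromophenol); 9 (prenyl bromide, 1-bromo-3-methylbut-2-ene)
Product: 10, 4-bromo-2-(3-methylbut-2-en-1-yl)phenol
Conditions: NaH, toluene, 0 °C to rt
Reagents that add atoms: prenyl bromide, CC(C)=CCBr
Why: ortho-selective C-allylation of a sodium phenoxide tight ion pair in a non-polar solvent (para position blocked by Br); the O-prenyl ether by-product is separable.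

**Step 6**
Reactants: 10; 6 (MOMCl)
Product: 11, 4-bromo-1-(methoxymethoxy)-2-(3-methylbut-2-en-1-yl)benzene
Conditions: MOMCl, i-Pr2NEt, CH2Cl2, 0 °C to rt
Reagents that add atoms: MOMCl, COCCl
Why: routine MOM protection; removes the acidic OH before lithiation.

**Step 7**
Reactants: 11; 12 (triisopropyl borate)
Product: 13, [4-(methoxymethoxy)-3-(3-methylbut-2-en-1-yl)phenyl]boronic acid
Conditions: B(Oi-Pr)3, then n-BuLi, THF/toluene, −78 °C (in situ quench); sat. aq. NH4Cl
Reagents that add atoms: triisopropyl borate, CC(C)OB(OC(C)C)OC(C)C; water, O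
Why: Br/Li exchange at −78 °C outruns ortho-lithiation and benzylic/allylic deprotonation, the aryllithium is trapped at once by borate, and the NH4Cl hydrolysis is too mild to cleave MOM (lithiation–borylation).

**Step 8 (key step)**
Reactants: 7; 13 (2 equiv)
Product: 14, (2S)-7-(methoxymethoxy)-2-[4-(methoxymethoxy)-3-(3-methylbut-2-en-1-yl)phenyl]-8-(3-methylbut-2-en-1-yl)-2,3-dihydro-4H-chromen-4-one
Conditions: [RhCl(C2H4)2]2 (2.5 mol %), (S,S)-Ph-bod [(1S,4S)-2,5-diphenylbicyclo[2.2.2]octa-2,5-diene] (5.5 mol %), KOH (10 mol %), toluene/H2O 10:1, 40 °C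
Reagents that add atoms: none beyond the aryl donor 13, CC(C)=CCc1cc(B(O)O)ccc1OCOC (water supplies only H)
Why: Hayashi–Miyaura Rh-catalysed asymmetric 1,4-addition to a chromone; the (S,S)-diene–Rh–aryl attacks the enone face that gives (S)-3-arylcyclohexanones, which maps onto (2S)-flavanone, while the trisubstituted prenyl alkenes do not insert and the toluene/low-base medium suppresses ring-opening and racemisation.

**Step 9**
Reactants: 14
Product: 15, (S)-glabrol
Conditions: 3 M aq. HCl, MeOH, rt; neutral work-up (no base)
Reagents that add atoms: none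
Why: acid-catalysed acetal hydrolysis of both MOM ethers; dilute acid at rt is too weak to hydroalkoxylate the prenyl groups to chromans, and avoiding base prevents retro-oxa-Michael racemisation of the 4'-hydroxyflavanone.

## Compound list

1 | 7-hydroxy-4H-chromen-4-one | O=c1ccoc2cc(O)ccc12 | starting material
2 | 3-chloro-3-methylbut-1-yne | C#CC(C)(C)Cl | starting material
3 | 7-[(2-methylbut-3-yn-2-yl)oxy]-4H-chromen-4-one | O=c1ccoc2cc(OC(C)(C)C#C)ccc12 | intermediate
4 | 7-[(2-methylbut-3-en-2-yl)oxy]-4H-chromen-4-one | O=c1ccoc2cc(OC(C)(C)C=C)ccc12 | intermediate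
5 | 7-hydroxy-8-(3-methylbut-2-en-1-yl)-4H-chromen-4-one | O=c1ccoc2c(CC=C(C)C)c(O)ccc12 | intermediate
6 | chloromethyl methyl ether (MOMCl) | COCCl | starting material
7 | 7-(methoxymethoxy)-8-(3-methylbut-2-en-1-yl)-4H-chromen-4-one | O=c1ccoc2c(CC=C(C)C)c(OCOC)ccc12 | intermediate
8 | 4-bromophenol | Oc1ccc(Br)cc1 | starting material
9 | prenyl bromide (1-bromo-3-methylbut-2-ene) | CC(C)=CCBr | starting material
10 | 4-bromo-2-(3-methylbut-2-en-1-yl)phenol | CC(C)=CCc1cc(Br)ccc1O | intermediate
11 | 4-bromo-1-(methoxymethoxy)-2-(3-methylbut-2-en-1-yl)benzene | CC(C)=CCc1cc(Br)ccc1OCOC | intermediate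
12 | triisopropyl borate | CC(C)OB(OC(C)C)OC(C)C | starting material
13 | [4-(methoxymethoxy)-3-(3-methylbut-2-en-1-yl)phenyl]boronic acid | CC(C)=CCc1cc(B(O)O)ccc1OCOC | intermediate
14 | (2S)-7-(methoxymethoxy)-2-[4-(methoxymethoxy)-3-(3-methylbut-2-en-1-yl)phenyl]-8-(3-methylbut-2-en-1-yl)-2,3-dihydro-4H-chromen-4-one | CC(C)=CCc1cc([C@@H]2CC(=O)c3ccc(OCOC)c(CC=C(C)C)c3O2)ccc1OCOC | intermediate
15 | (S)-glabrol, (2S)-7-hydroxy-2-[4-hydroxy-3-(3-methylbut-2-en-1-yl)phenyl]-8-(3-methylbut-2-en-1-yl)-2,3-dihydro-4H-chromen-4-one | CC(C)=CCc1cc([C@@H]2CC(=O)c3ccc(O)c(CC=C(C)C)c3O2)ccc1O | target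

## Summary

**Total steps:** 9 (chromone arm 4, boronic acid arm 3, union 1, deprotection 1).
**Longest linear sequence:** 6 (Steps 1, 2, 3, 4, 8, 9).

**Three steps most likely to fail, with fallbacks:**

1. **Step 8** (low conversion on the electron-rich 7-alkoxychromone, ring-opening/double arylation, or insufficient ee). Fallback: abandon the C2–aryl disconnection. Convert 11 to the aldehyde (n-BuLi/DMF), condense it with 2-hydroxy-4-(methoxymethoxy)-3-prenylacetophenone (Claisen–Schmidt), cyclise the chalcone to racemic 14, and recover (S)-14 by Ru–TsDPEN transfer-hydrogenation kinetic resolution.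
2. **Step 9** (acid-induced chroman formation from the o-prenylphenols, or partial racemisation). Fallback: change the protecting-group strategy to TIPS ethers on both fragments from Steps 4 and 6, and unmask at the end with buffered fluoride (TBAF/AcOH or HF·pyridine) so no protic acid meets the prenyl groups.
3. **Step 3** (C6/C8 regioisomer mixture or loss of the tertiary allyl group). Fallback: do the Claisen one stage earlier on 2-hydroxy-4-(1,1-dimethylallyloxy)acetophenone, where the chelated ortho-OH fixes migration to C3. Then MOM-protect, form the enaminone with DMF-DMA and cyclise to chromone 7.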